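**Retrosynthetic overview** (C1 = ester carbonyl carbon)
1. The C7–C8 bond of 7 is cut homolytically into two primary alkyl radicals, tridecyl (C8–C20) and 7-(benzyloxy)-7-oxoheptyl (C1–C7). Each is traced back to the carboxylic acid with one more carbon: myristic acid 4 and benzyl hydrogen suberate 3.
2. Both carbons are generated in the same way, by anodic one-electron oxidation of a carboxylate, and are joined radical to radical in a mixed Kolbe electrolysis. The two CO2H groups are traceless activators that leave as CO2, so nothing has to be removed afterwards.
3. Enabling feature: C7 and C8 are plain CH2 groups inside the unbranched polymethylene run C2–C19. Neither has an adjacent branch, heteroatom or π-system, and five CH2 groups separate C7 from the carbonyl C1, so both radicals couple rather than oxidise further. The ester unit (C1, its two oxygens, the OCH2 and the phenyl ring) is a spectator.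
4. Half ester 3 comes from suberic acid 1 and benzyl alcohol 2 by monoesterification.
5. No ring is formed at any stage. The only ring, the phenyl ring, is bought intact with 2.

Key step: step 2

Remark on the chemistry: the target has no stereocentre, so no compound in the route needs a stereodescriptor.

**Step 1**
Reactants: 1 suberic acid (octanedioic acid); 2 benzyl alcohol
Product: 3 benzyl hydrogen suberate (8-(benzyloxy)-8-oxooctanoic acid)
Conditions: 1 (3 equiv), 2 (1 equiv), p-TsOH·H2O (cat.), toluene, reflux, Dean–Stark; cool and filter off unreacted 1; extract 3 into aq. NaHCO3, acidify, re-extract
Reagents that add atoms: none
Why: Fischer esterification with azeotropic water removal, in which the excess of diacid biases the statistical outcome toward the monoester, unreacted 1 crystallises from cold toluene, and the neutral diester stays in the organic phase during the base extraction.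

**Step 2**
Reactants: 3 benzyl hydrogen suberate; 4 myristic acid (tetradecanoic acid)
Product: 7 benzyl eicosanoate, via tridecyl radical 5 (not isolated), via 7-(benzyloxy)-7-oxoheptyl radical 6 (not isolated)
Conditions: 3 (1 equiv), 4 (4 equiv), KOH (5 mol% of total CO2H), MeOH–pyridine 4:1, undivided cell, smooth Pt anode and Pt cathode, constant current 0.25–0.5 A cm⁻², 40–45 °C, periodic polarity reversal; stopped while still weakly acidic, AcOH quench; aq. Na2CO3 wash, silica gel chromatography
Reagents that add atoms: none
Why: In this mixed Kolbe electrolysis both carboxylates are oxidised by one electron at the platinum anode and lose CO2, giving the primary radicals 5 and 6 at high local concentration in the electrode layer, where they combine to form the C7–C8 bond while acid protons are reduced to hydrogen at the cathode. The closest known reaction type is the crossed Kolbe coupling of a fatty acid with an alkyl hydrogen alkanedioate, the classical electrochemical chain extension of fatty acids. No ring is closed and no stereocentre is created. Radical coupling must win over a second oxidation to carbocations (Hofer–Moest path), and this is secured by both radical carbons being unsubstituted primary CH2 groups and by smooth Pt, high current density and a weakly acidic, only partly neutralised electrolyte. Cross- versus homocoupling is purely statistical, so the cheap acid 4 is used in excess to channel radical 6 into 7, and the three coupling products carry zero, one and two ester groups and should therefore separate cleanly on silica. The benzyl ester should survive because free acid buffers the medium, so no methoxide builds up before the end point, and because the acyloxymethyl-substituted phenyl ring is harder to oxidise than the carboxylate layer covering the anode.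

**Compound list**
1 | suberic acid (octanedioic acid) | OC(=O)CCCCCCC(=O)O | starting material
2 | benzyl alcohol | OCc1ccccc1 | starting material
3 | benzyl hydrogen suberate (8-(benzyloxy)-8-oxooctanoic acid) | OC(=O)CCCCCCC(=O)OCc1ccccc1 | intermediate
4 | myristic acid (tetradecanoic acid) | CCCCCCCCCCCCCC(=O)O | starting material
5 | tridecyl radical | CCCCCCCCCCCC[CH2] | intermediate
6 | 7-(benzyloxy)-7-oxoheptyl radical | [CH2]CCCCCC(=O)OCc1ccccc1 | intermediate
7 | benzyl eicosanoate (eicosanoic acid phenylmethyl ester) | CCCCCCCCCCCCCCCCCCCC(=O)OCc1ccccc1 | target

**Total step count:** 2
**Longest linear sequence:** 2

**Steps most likely to fail** (the route has only two steps, so both are ranked and no third can be named)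

1. Step 2. Three processes threaten it:
   - Each radical may couple statistically with itself, which drains 3.
   - The waxy products dissolve poorly in methanol and may foul the anode. Current density would then fall and the reaction would drift toward two-electron oxidation, with solvent capture and elimination.
   - The benzyl ester may undergo methanolysis if the electrolyte is allowed to turn alkaline.

   The fallback replaces radical dimerisation by a polar, metal-catalysed sp3–sp3 coupling. It sets out from 2, which is esterified with commercial 7-bromoheptanoic acid (cat. p-TsOH, toluene, Dean–Stark) to give benzyl 7-bromoheptanoate F1. Commercial 1-bromotridecane and magnesium in THF give tridecylmagnesium bromide F2. Slow addition of F2 to F1 with Li2CuCl4 (3 mol%) and NMP in THF at 0 °C is a copper-catalysed Kumada-type alkyl–alkyl coupling. It should displace the primary bromide faster than the Grignard reagent attacks the ester, form the same C7–C8 bond, and come back to the route at 7.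

2. Step 1. Double esterification may occur, and the half ester may not be fully separated from unreacted diacid. Carried-over diacid would then couple at both ends in the electrolysis. The fallback avoids making a benzyl half ester and attaches the benzyl group after the C–C coupling. It sets out from 4, which is electrolysed under the conditions of step 2 with commercial methyl hydrogen suberate (8-methoxy-8-oxooctanoic acid) to give methyl eicosanoate F3. Methanolysis is harmless for this ester. Transesterification of F3 with an excess of 2 (cat. Ti(OiPr)4, toluene, reflux, methanol distilled off) comes back to the route at 7.

**Further compounds**
F1 | step 2 | benzyl 7-bromoheptanoate | BrCCCCCCC(=O)OCc1ccccc1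
F2 | step 2 | tridecylmagnesium bromide | CCCCCCCCCCCCC[Mg]Br
F3 | step 1 | methyl eicosanoate | CCCCCCCCCCCCCCCCCCCC(=O)OC
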